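- Two numbers are asked and one verdict between them, and all three hang on the share s of target in target plus isomer of the product.

| flask | substrate | remark | time |
|---|---|---|---|
| teal | 0.31 M | run made earlier |  |
| ochre | 1.1 M | run made earlier |  |
| south-east | 0.80 M |  | 1.5 h |
| south-west | 0.25 M |  | 5.0 h |

- teal (time / h: target / %, isomer of the product / %, substrate / %): 0.200: 48.9, 26.7, 23.6; 0.667: 32.7, 46.8, 13.3; 1.33: 29.3, 55.6, 11.9; 2.00: 26.1, 56.5, 13.5; 2.50: 26.5, 55.7, 12.5
- ochre (time / h: target / %, isomer of the product / %, substrate / %): 0.200: 44.5, 25.3, 21.7; 0.417: 36.3, 39.0, 15.5; 0.667: 31.4, 45.5, 14.4; 1.33: 27.2, 50.2, 12.5; 2.50: 22.2, 49.1, 10.7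

(each reading ± 1 percentage point)

1. the winner by share of target in all that became target or isomer of the product; "neither" if no more than 2 percentage points parts them (south-east / south-west / neither)
2. share of target in all that became target or isomer of the product, south-east
3. share of target in all that became target or isomer of the product, south-west



- At a fixed time s looks nearly constant: at 0.667 h the teal run, charged at 0.31 M, reads 41.1%, and the ochre run, charged at 1.1 M, reads 40.8%, so I freeze concentration and follow s through time.
- My doubt is the ochre balance, which at its last reading stands at 82.0% of the charge against 94.7% in the teal run, but its last s is 31.1%, and I accept that beside the plateau of 31.9% from the last two teal readings.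
- As a first guess, south-east at 1.5 h resembles the teal reading at 1.33 h, whose excess x, meaning s minus the plateau, is 2.6 percentage points, which would make south-east the winner; but with 1 point of scatter per reading, I won't rest a verdict on a margin of 2 points on that small excess.
- So I use the large teal excesses: x falls from 33 points at 0.200 h to 9.2 points at 0.667 h, and from these two readings I read a rate constant k of 2.72 h⁻¹ and a relaxation half-life of 0.255 h, the time in which x halves.
- Carried on to 1.5 h, x in south-east comes out by my reckoning at 0.96 points, so I estimate s there at 32.9%; for south-west at 5.0 h I estimate 31.9%, and the estimated gap of 0.96 points is smaller than the margin, so I say neither.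
- This k predicts 1.5 points at 1.33 h where the teal run read 2.6 points, a miss of about one scatter, so I keep it.
- The forecast differs from mine, naming south-east with 33.6% against 31.2%: “The gap is narrowly above 2 points.”

The flasks give 32.8% for south-east and 32.1% for south-west, so the verdict is neither.

    substrate ⇌ target (K = 2.20, k = 0.00360 s⁻¹)
    target ⇌ isomer of the product (K = 2.10, k = 3.20 × 10⁻⁴ s⁻¹)
    isomer of the product ⇌ substrate (k = 1.50 × 10⁻⁴ s⁻¹)
    2 substrate → homo dimer (k = 2.70 × 10⁻⁴ M⁻¹ s⁻¹)

South-east holds 10.1% of its charge as homo dimer at 1.50 h, each counted as two substrate, yet leaving that step out shifts its share by less than the margin. The neighbouring flask, south-west read at 3.0 h, lies 9.15 half-lives past the teal reading at 0.667 h, which leaves x at 0.016 points and s at 31.9%, and that flask gives 32.2%.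

The data are calculated from invented constants, noise included.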